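(The numbers in the tables are calculated with constants of no real substance.)

Late in the two earlier runs, at 6.00 min, X had been fed over 3.0 min into a flask of E and Z, and I set the two products side by side, since what is asked is how the share of G in G plus J (the selectivity to G) moves with the starting c_E.

in all of them: X 0.11 M (fed, over 3.0 min)
- green: E 0.073 M; Z 0.055 M; run made earlier; the fed solution adds 1.0 times the starting volume
- red: E 0.39 M; Z 0.055 M; run made earlier; the fed solution adds 1.0 times the starting volume
- Tuesday's: E 0.120 M; Z 0.0550 M; the fed solution adds 1.0 times the starting volume; time 6.0 min
- Monday's: E 0.150 M; Z 0.0550 M; the fed solution adds 1.0 times the starting volume; time 6.0 min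
- Saturday's: E 0.250 M; Z 0.0550 M; the fed solution adds 1.0 times the starting volume; time 6.0 min
- Thursday's: E 0.400 M; Z 0.0550 M; the fed solution adds 1.0 times the starting volume; time 6.0 min
- Friday's: E 0.600 M; Z 0.0550 M; the fed solution adds 1.0 times the starting volume; time 6.0 min

| run | time / min | G / % | J / % |
|---|---|---|---|
| green | 0.500 | 0.2 | 1.7 |
| green | 0.667 | 0.6 | 3.0 |
| green | 1.00 | 1.1 | 4.6 |
| green | 1.50 | 1.3 | 6.3 |
| green | 2.50 | 3.8 | 10.3 |
| green | 4.00 | 6.5 | 15.0 |
| green | 6.00 | 7.4 | 20.0 |
| red | 0.500 | 0.5 | 4.4 |
| red | 0.667 | 0.5 | 5.0 |
| red | 1.00 | 0 | 8.3 |
| red | 1.50 | 0.3 | 12.9 |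
| red | 2.50 | 2.1 | 19.5 |
| red | 4.00 | 1.1 | 27.8 |
| red | 6.00 | 2.6 | 38.2 |

(standard deviation of a reading: 0.5 percentage points)

- charges are per starting volume, the dose included; the dosed solution carries all of it
- percentages count the whole charge, also what has not yet gone in
- "hardly changes" means that all values lie within two and a half points (for a concentration: within two and a half percent of the largest)

- share of G in all that became G or J for Tuesday's, Monday's, Saturday's, Thursday's, Friday's, in this order
- how the row runs (hardly changes / rises, then falls / falls all the way / rises all the way / falls, then rises)

The J reading of the green run amounted to 50.1 % of its charged E and that of the red run to 49.0 %, while the G reading, reckoned per starting volume, amounted to 0.0135 M in the green run and 0.0130 M in the red run, although c_E differed 5.34 times. So in these two runs J followed c_E and G did not, which gave me one quantity to reckon in two independent ways: c_E times the ratio of the G reading to the J reading. The green run gives 0.0270 M and the red run 0.0265 M, and I trusted this agreement as far as the scatter of 0.5 percentage points on a red G reading of 2.6 % allows. The mean of the two, 0.0268 M, a reading with their scatter, I carried on as the crossing concentration, the starting c_E at which, by this reckoning for the time of these readings, G and J come out equal in this recipe. By my rule J holds the larger part above it, and the share is the crossing concentration over itself plus c_E. Tuesday's has the lowest c_E of the asked flasks and still stands above the crossing, so my rule gave 18.2 % for Tuesday's and 4.27 % for Friday's, with a steady fall between them.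

The forecast, on the ground that “G appears to depend on X (and perhaps Z), not on E”, gave 18.4 %, 15.3 %, 9.7 %, 6.3 % and 4.3 %, and said the row falls all the way; my figures for Tuesday's and Friday's stand slightly lower.

The simulation gave 20.0 %, 16.8 %, 11.1 %, 7.50 % and 5.37 %, and the row falls all the way.

    E → J (k = 0.112 /min)
    X → G (k = 0.0779 /min)
    X ⇌ E (K = 1.35, k = 0.0142 /min)
    2 X → Q (k = 7.01 /M/min)
    X + Z → D (k = 7.18 /M/min)

Against the carried 0.0268 M, the same quantity, c_E times the ratio of G to J, taken from the flasks' own shares comes to 0.0300 M for Tuesday's and 0.0340 M for Friday's, the higher of the two. In Tuesday's the half-life of E by the reaction of E to J, 6.2 min at 6.00 min, lay close to the asked time, and about half of the charged E was left. Friday's, with 5.00 times that c_E, still had 48 % of its charged E there, unbound, at 6.00 min.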